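All constants were set for the occasion; the rest is arithmetic.

The pitfall is to treat the free catalyst as a constant, as if the charge stayed at work through the run; in this flask it goes in pairs, while substrate turns into isomer of the product A without any catalyst.

common to all: free catalyst 34 mM; impurity 3.7 mM
- noon: substrate 0.26 M; time 4.0 min; everything together in a closed stirred flask, run for 4.0 min
- midnight: substrate 0.26 M; a single well-mixed tank run continuously and read at steady state, 4.0 min in it on average
- summer: substrate 0.26 M (fed, over 3.20 min); time 4.0 min; all but substrate at the start; substrate goes in evenly over 3.20 min, the run ends at 4.0 min

    substrate + free catalyst ⇌ target + free catalyst, rate k1*[substrate]*[free catalyst] forward; the back reaction follows from the equilibrium constant (K1 = 2.7, k1 = 5.1 M⁻¹ s⁻¹)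
    free catalyst + impurity → spent catalyst B (k2 = 6700 M⁻¹ s⁻¹)
    substrate + free catalyst ⇌ isomer of the product B + free catalyst, rate k3*[substrate]*[free catalyst] forward; the back reaction follows from the equilibrium constant (K3 = 0.63, k3 = 0.91 M⁻¹ s⁻¹)
    substrate ⇌ isomer of the product A (K4 = 2.0, k4 = 0.042 s⁻¹)
    2 free catalyst → spent catalyst A (k5 = 2.9 M⁻¹ s⁻¹)

- a doubled species enters its step squared and goes two at a time
- the stated concentrations are those of everything mixed, before any reaction; amounts are the same in each set-up
- the feed brings no volume worth counting
- run time (noon): 4.0 min

- the set-up with the highest amount of target at the outlet or at the end, in percent of the substrate put in ("none" if the first two lie within 2 percentage points) (noon / midnight / summer / none)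
- amount of target at the outlet or at the end, in percent of the substrate put in, noon
- amount of target at the outlet or at the end, in percent of the substrate put in, midnight
- amount of target at the outlet or at the end, in percent of the substrate put in, summer

Dividing the forward rate from substrate to target by that from substrate to isomer of the product A cancels substrate and leaves free catalyst against a single number, 24.2 % of the catalyst charge: the crossover fraction, the share of the catalyst charge at which these two forward rates are equal. Above it substrate leaves faster toward target; below it, faster toward isomer of the product A.

The ladder starts with impurity, whose half-life against free catalyst is 0.00304 s. Pair loss at the start runs at 0.0080 of the impurity path, so impurity removes 10.9 % of the charge. Next comes the half-life of substrate toward target, 0.067 min, shorter than the first pair-loss half-life of the catalyst, 0.0948 min. Then come the half-lives toward isomer of the product A, 0.28 min, and isomer of the product B, 0.37 min.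

By this reckoning free catalyst reaches the crossover fraction at 0.254 min. Counted with the catalyst as it falls, the forward path toward target in noon has run 1.65 half-lives by then and 4.78 by 4.0 min, so this reckoning expects noon near the equilibrium share of target, 42.7 %. In summer, 7.94 % of the substrate has entered by then, so the remainder meets catalyst below crossover. By the same reckoning the midnight tank holds a steady 12.7 % of the charge, also below crossover. The reckoning places midnight between the others, without a figure.

The forecast names noon, with 44 %, 37 % and 27.5 % for noon, midnight and summer, holding that “the slow feed delivers most substrate after the catalyst has died”.

The simulation gives 44.4 %, 37.0 % and 24.2 %, so noon stands highest, as forecast.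

At 4.00 min free catalyst in noon stands at 2.06 % of its charge, 0.0851 of the crossover fraction. The neighbour charged with 0.0085 M free catalyst begins, after impurity, at 0.583 of its own crossover and ends with 36.2 % target and 38.1 % isomer of the product A, against 44.4 % and 30.8 % in noon. Noon is nearly at rest: ten times the time takes target from 44.4 % to 43.3 %. Summer is not, since at 40.0 min its target goes from 24.2 % to 39.1 %.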